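**Assumptions**
- Aspidin has no stereocenters (the gem-dimethyl carbon is not stereogenic), so there is no enantiomer to control. The SMILES is one enol tautomer of the triketone.
- BF3-mediated butyrylation of 5-methoxyresorcinol gives mainly the 2,4-dihydroxy-6-methoxy ketone. Two equivalent positions flank OMe/OH, against one position between the two OH groups. The minor isomer is removed by chromatography.

## Retrosynthetic overview
1. Aspidin comes from a one-pot double C-methylation (MeI/NaOMe) of the methylene-bridged bis(acylphloroglucinol) **8**. The C-Me carbon of the left ring becomes the gem-dimethyl carbon, so the cyclohexanetrione ring is made by dearomatization rather than from filicinic acid. The right-ring CH is methylated to give the aryl-CH3.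
2. **8** comes from an o-quinone-methide coupling of the Mannich base of methylphlorbutyrophenone (**7**) with 2,4-dihydroxy-6-methoxybutyrophenone (**5**). The bridge lands on the carbon flanked by two OH groups, which blocks it. The later methylation is then forced onto the carbon flanked by OH and OMe, which places the C-methyl next to the OMe as in aspidin.
3. Both aromatic units are made by BF3-mediated butyrylation of commercial polyphenols. Ring order: both aromatic rings are present from the start; the gem-dimethylcyclohexanetrione ring forms in the last step.

## Route

**Step 1**
Reactants: 1 (2-methylbenzene-1,3,5-triol), 2 (butanoic acid)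
Product: 3 (1-(2,4,6-trihydroxy-3-methylphenyl)butan-1-one)
Conditions: BF3·OEt2, 85 °C, 2 h
Reagents that add atoms: butanoic acid, CCCC(=O)O
Why: Friedel–Crafts (BF3) C-acylation of an activated phloroglucinol. C4 and C6 of 1 are equivalent, so only one regioisomer forms.

**Step 2**
Reactants: 4 (5-methoxybenzene-1,3-diol), 2 (butanoic acid)
Product: 5 (1-(2,4-dihydroxy-6-methoxyphenyl)butan-1-one)
Conditions: BF3·OEt2, 85 °C, 2 h; chromatographic removal of the 2,6-dihydroxy-4-methoxy isomer
Reagents that add atoms: butanoic acid, CCCC(=O)O
Why: Friedel–Crafts acylation at the two equivalent carbons flanked by OMe and OH (statistically favored). This places the acyl group next to OMe, as in aspidin, and leaves the carbon between the two OH groups free.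

**Step 3**
Reactants: 3, 6 (Eschenmoser's salt)
Product: 7 (1-[3-(dimethylaminomethyl)-2,4,6-trihydroxy-5-methylphenyl]butan-1-one)
Conditions: Me2N+=CH2 I− (1.05 equiv), MeCN, 25 °C, 3 h
Reagents that add atoms: Eschenmoser's salt, C[N+](C)=C.[I-]
Why: Mannich aminomethylation of the only free ring carbon of 3. The product has no remaining ring C–H, so it cannot self-condense through carbon and serves only as an o-quinone-methide precursor.

**Step 4**
Reactants: 7, 5 (3 equiv)
Product: 8 (methylene-bridged bis(acylphloroglucinol))
Conditions: 1,4-dioxane, 100 °C, N2 sweep to remove Me2NH, 16 h
Reagents that add atoms: none (Me2NH is lost)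
Why: Mannich base → o-quinone methide (loss of Me2NH) followed by C-benzylation (1,4-addition). Excess 5 attacks through C3, the most nucleophilic carbon, flanked by two OH groups and para to OMe (cf. C3-prenylation of 2,4-dihydroxy-6-methoxyacetophenone). The excess also suppresses double benzylation of 5. No stereocenters are formed.

**Step 5**
Reactants: 8, 9 (MeI)
Product: 10 (aspidin)
Conditions: NaOMe (5 equiv), MeI (2.5 equiv), MeOH, 0 → 45 °C, 24 h, then aq. HCl (pH 2) and extraction
Reagents that add atoms: iodomethane, CI
Why: Proposed new method: exhaustive C-methylation, as used for phloroglucinol-derived gem-dimethyl triketones, applied here to two different sites of one molecule.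
- Left ring: the anion of the electron-rich 2,4,6-trihydroxy-3-methyl-5-benzylacylbenzene is C-methylated at the less hindered C-Me carbon rather than the benzyl carbon. This dearomatizes the ring to the 2,2-dimethylcyclohexane-1,3,5-trione enolate, a stable acidic sink (pKa ≈ 4) that resists further alkylation.
- Right ring: the only free CH, flanked by OH and OMe, is C-methylated to the aryl-CH3. Protic MeOH favors C- over O-alkylation.
- The remaining right-ring positions are blocked, and dearomatizing a ring that carries an OMe gives no stabilized enolate, so over-methylation there is disfavored.
- No stereocenters are formed.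

## Compound list
1 | 2-methylbenzene-1,3,5-triol | Cc1c(O)cc(O)cc1O | starting material
2 | butanoic acid | CCCC(=O)O | starting material
3 | 1-(2,4,6-trihydroxy-3-methylphenyl)butan-1-one | CCCC(=O)c1c(O)c(C)c(O)cc1O | intermediate
4 | 5-methoxybenzene-1,3-diol | COc1cc(O)cc(O)c1 | starting material
5 | 1-(2,4-dihydroxy-6-methoxyphenyl)butan-1-one | CCCC(=O)c1c(O)cc(O)cc1OC | intermediate
6 | Eschenmoser's salt (dimethylmethyleneammonium iodide) | C[N+](C)=C.[I-] | starting material
7 | Mannich base of 3 | CCCC(=O)c1c(O)c(C)c(O)c(CN(C)C)c1O | intermediate
8 | methylene-bridged bis(acylphloroglucinol) | CCCC(=O)c1c(O)c(C)c(O)c(Cc2c(O)c(C(=O)CCC)c(OC)cc2O)c1O | intermediate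
9 | iodomethane | CI | starting material
10 | aspidin (achiral) | CCCC(=O)C1=C(O)C(Cc2c(O)c(C)c(OC)c(C(=O)CCC)c2O)=C(O)C(C)(C)C1=O | target

## Summary
Total steps: 5.
Longest linear sequence: 4 steps (1 → 3 → 7 → 8 → 10, counting step 1, step 3, step 4, step 5 from 2-methylphloroglucinol).

**Three steps most likely to fail**
1. **Step 5 (chemoselective double C-methylation).**
   - Risks: methylation at the benzyl-bearing carbon, O-methylation of the triketone, or over-methylation.
   - Fallback: build butyrylfilicinic acid separately (3,3-dimethylpentane-2,4-dione, dimethyl carbonate/NaH, t-BuOK Dieckmann, then butyric acid/DCC/DMAP). Couple it at C4 with the Mannich base of 5, then install the right-ring CH3 by Eschenmoser aminomethylation and hydrogenolysis, so that no MeI ever meets the triketone.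
2. **Step 4 (bridge regiochemistry at C3 versus C5 of 5, and polybenzylation).**
   - Fallback: reverse the polarity. Aminomethylate 5 with Eschenmoser's salt at low temperature and separate the C3 Mannich base from the C5 isomer. Then trap its o-quinone methide with 3 as the nucleophile, whose only free carbon fixes the other partner.
3. **Step 2 (acylation regioselectivity of 5-methoxyresorcinol).**
   - Fallback: make 5 by a regiodefined route from butyrylphloroglucinol. Para-selective O-benzylation (BnBr, K2CO3), then ortho O-methylation (MeI, K2CO3), then hydrogenolysis (H2, Pd/C).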